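## Retrosynthetic overview

1. Target 9 comes from its bis-TBS ether 8 by desilylation. The cyclohexene is the only ring made in the route, all arenes being bought. It is numbered C1 = quaternary diacyl carbon, C2 = CH(aryl), C3=C4, C5, C6.
2. 8 comes from the acyclic, achiral 4-(5-arylpenta-2,4-dienyl)curcumin 7 by cutting C1–C2. The forward reaction is an enantioselective Pd–H cycloisomerisation (intramolecular 1,4-hydroalkylation of the diene). One operation makes the ring, the quaternary C1, the stereocentre C2 and the cis C3=C4 bond.
3. Enabling feature: C2 is benzylic to the 3,4-dimethoxyphenyl ring and allylic to C3=C4, and it adjoins C1, the central carbon of a β-diketone (C4 of curcumin). C2–C3–C4 is therefore a latent aryl-stabilised π-allyl cation, reachable by protonating a 1-aryl-1,3-diene at C5, and C1 is a soft enolate. Two π-nucleophilic carbons are joined by reversing the polarity of the diene.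
4. 7 comes from bis-TBS-curcumin 2 and pentadienyl carbonate 6 (Tsuji–Trost, forms C1–C6). 6 comes from 3,4-dimethoxycinnamaldehyde 3 and vinylmagnesium bromide 4. 2 comes from curcumin 1.

Key step: step 5

Remark: β-diketones are drawn as diketo tautomers, and the (S)-configured ligand of step 5 is assumed to lead to the (R)-product; the sense of induction has to be verified on 8, and the equally available (R)-ligand is taken if it is opposite.

## Route

Step 1
Reactants: 1 curcumin
Product: 2 bis-O-TBS-curcumin, (1E,6E)-1,7-bis[4-(tert-butyldimethylsilyloxy)-3-methoxyphenyl]hepta-1,6-diene-3,5-dione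
Conditions: TBSCl (2.3 equiv), imidazole (5 equiv), DMF, rt; aqueous work-up
Reagents that add atoms: tert-butyldimethylsilyl chloride, CC(C)(C)[Si](C)(C)Cl
Why: Phenol silyl ether formation masks both acidic, nucleophilic OH groups for the two Pd steps, and any enol silyl ether should be hydrolysed on aqueous work-up.

Step 2
Reactants: 3 (E)-3,4-dimethoxycinnamaldehyde; 4 vinylmagnesium bromide
Product: 5 (E)-1-(3,4-dimethoxyphenyl)penta-1,4-dien-3-ol (racemic)
Conditions: THF, −78 → 0 °C; then pH 7 buffer
Reagents that add atoms: none
Why: Grignard 1,2-addition to an enal; the carbinol centre forms as a racemate, which does not matter because it is erased in step 4.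

Step 3
Reactants: 5 (E)-1-(3,4-dimethoxyphenyl)penta-1,4-dien-3-ol
Product: 6 (E)-1-(3,4-dimethoxyphenyl)penta-1,4-dien-3-yl methyl carbonate (racemic)
Conditions: ClCO2Me (1.3 equiv), pyridine (2 equiv), CH2Cl2, −10 → 0 °C; neutral work-up, used without long storage
Reagents that add atoms: methyl chloroformate, COC(=O)Cl
Why: O-acylation with a chloroformate gives the allylic carbonate needed for base-free Tsuji–Trost ionisation, and low temperature with a non-acidic work-up should keep the doubly allylic C–O bond intact.

Step 4
Reactants: 2 bis-O-TBS-curcumin (1.5 equiv, excess recovered); 6 pentadienyl methyl carbonate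
Product: 7 (1E,6E)-4-[(2E,4E)-5-(3,4-dimethoxyphenyl)penta-2,4-dien-1-yl]-1,7-bis[4-(tert-butyldimethylsilyloxy)-3-methoxyphenyl]hepta-1,6-diene-3,5-dione
Conditions: Pd(PPh3)4 (3 mol %), THF, 0 °C → rt, stopped at full consumption of 6
Reagents that add atoms: none
Why: Tsuji–Trost allylic alkylation, in which Pd(0) ionises 6 to an aryl-pentadienyl complex, the methoxide released with CO2 deprotonates the β-diketone, and the soft enolate attacks the unhindered CH2 terminus to give the fully conjugated (E,E)-aryldiene, with no stereocentre created because the two acyl arms on the new tertiary carbon are identical.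

Step 5
Reactants: 7 4-(5-arylpenta-2,4-dienyl)-bis-O-TBS-curcumin
Product: 8 1,1'-[(2R)-2-(3,4-dimethoxyphenyl)cyclohex-3-ene-1,1-diyl]bis{(2E)-3-[4-(tert-butyldimethylsilyloxy)-3-methoxyphenyl]prop-2-en-1-one}
Conditions: CpPd(η3-C3H5) (5 mol %), (S)-(CF3)3-t-BuPHOX (6 mol %), Et3NH·BArF4 (10 mol %), Et3N (20 mol %), Et2O–CH2Cl2, 0.02 M, 25 °C, dark
Reagents that add atoms: none
Why: Proposed new method: the chiral Pd(0) complex binds the s-cis 1-aryl-1,3-diene of 7 and the ammonium co-catalyst (which relays the acidic C–H of the β-diketone) protonates the diene carbon next to the CH2 group (future C5), so that the electron-rich diene becomes a cationic 1-aryl-3-alkyl-η3-allylpalladium unit (future C2–C3–C4) with the alkyl arm anti and the tethered diketonate as counter-ion, i.e. two π-nucleophilic carbons are turned into an acceptor/donor pair. The diketonate carbon then attacks the benzylic allyl terminus on the face opposite to Pd, which forms C1–C2, leaves the cis C3=C4 bond and returns Pd(0), overall a by-product-free cycloisomerisation (intramolecular 1,4-hydroalkylation). Closest known reaction types: the Pd–PHOX/ammonium-co-catalysed enantioselective intermolecular hydroalkylation of internal 1-aryl-1,3-dienes with β-dicarbonyl pronucleophiles, and the Pd(0)-catalysed rearrangement of 2-dienylcyclopropane-1,1-dicarbonyl compounds to cyclopentenes, where a tethered stabilised carbanion also closes on the far terminus of an anti-allyl complex; the intramolecular setting and bond formation at the aryl-bearing terminus are new. The cyclohexene closes in a 6-endo mode with respect to the allyl unit (all three allyl carbons become ring members). The single new stereocentre C2 is controlled by the P,N ligand, which decides on which enantiotopic face of the achiral diene Pd sits in the allyl complex that cyclises (attack anti to Pd and trans to P), while C1 is not stereogenic because its two acyl arms are identical. The step needs site selectivity (benzylic versus near allyl terminus, C versus O) and chemoselectivity (diene versus two enones): the two-carbon tether makes C-attack at the near terminus a strained four-ring closure and O-attack an allyl enol ether formation, both reversible under Pd(0), so that the cyclohexene is the only irreversible exit, the 3,4-dimethoxyphenyl ring directs protonation to the terminus that gives the aryl-conjugated allyl, and the enones can only bind reversibly like dba.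

Step 6
Reactants: 8 bis-TBS ether of the target
Product: 9 target, 1,1'-[(2R)-2-(3,4-dimethoxyphenyl)cyclohex-3-ene-1,1-diyl]bis[(2E)-3-(4-hydroxy-3-methoxyphenyl)prop-2-en-1-one]
Conditions: TBAF (2.4 equiv), AcOH (3 equiv), THF, 0 °C
Reagents that add atoms: none
Why: Fluoride-mediated desilylation, in which the acetic acid buffer keeps the liberated phenoxides protonated so that the non-enolisable β-diketone should escape retro-Claisen cleavage, and C2 carries no acidic hydrogen and is not touched.

## Compound list

1 | curcumin, (1E,6E)-1,7-bis(4-hydroxy-3-methoxyphenyl)hepta-1,6-diene-3,5-dione | COc1cc(/C=C/C(=O)CC(=O)/C=C/c2ccc(O)c(OC)c2)ccc1O | starting material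
2 | bis-O-TBS-curcumin | COc1cc(/C=C/C(=O)CC(=O)/C=C/c2ccc(O[Si](C)(C)C(C)(C)C)c(OC)c2)ccc1O[Si](C)(C)C(C)(C)C | intermediate
3 | (E)-3,4-dimethoxycinnamaldehyde | COc1ccc(/C=C/C=O)cc1OC | starting material
4 | vinylmagnesium bromide | C=C[Mg]Br | starting material
5 | (E)-1-(3,4-dimethoxyphenyl)penta-1,4-dien-3-ol (racemic) | COc1ccc(/C=C/C(O)C=C)cc1OC | intermediate
6 | (E)-1-(3,4-dimethoxyphenyl)penta-1,4-dien-3-yl methyl carbonate (racemic) | COc1ccc(/C=C/C(OC(=O)OC)C=C)cc1OC | intermediate
7 | 4-[(2E,4E)-5-(3,4-dimethoxyphenyl)penta-2,4-dien-1-yl]-bis-O-TBS-curcumin | COc1cc(/C=C/C(=O)C(C/C=C/C=C/c2ccc(OC)c(OC)c2)C(=O)/C=C/c2ccc(O[Si](C)(C)C(C)(C)C)c(OC)c2)ccc1O[Si](C)(C)C(C)(C)C | intermediate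
8 | (2R)-cyclohexene, bis-TBS ether of the target | COc1cc(/C=C/C(=O)C2(C(=O)/C=C/c3ccc(O[Si](C)(C)C(C)(C)C)c(OC)c3)CCC=C[C@@H]2c2ccc(OC)c(OC)c2)ccc1O[Si](C)(C)C(C)(C)C | intermediate
9 | CNP0213153.1, 1,1'-[(2R)-2-(3,4-dimethoxyphenyl)cyclohex-3-ene-1,1-diyl]bis[(2E)-3-(4-hydroxy-3-methoxyphenyl)prop-2-en-1-one] | COc1cc(/C=C/C(=O)C2(C(=O)/C=C/c3ccc(O)c(OC)c3)CCC=C[C@@H]2c2ccc(OC)c(OC)c2)ccc1O | target

## Step count and risks

Total step count: 6. Longest linear sequence: 5 steps (3 → 5 → 6 → 7 → 8 → 9).

**1. Step 5 (Proposed new method).**
- Risks: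
  - Proton delivery to the aryl-bearing diene terminus, followed by five-ring closure.
  - Stalling at the reversible O-closure stage.
  - Weak enantiofacial discrimination.
  - Slow racemisation by re-ionisation of the new allylic C–C bond.
  - Thermal intramolecular Diels–Alder reaction of the diene with one enone arm.
- Fallback (known chemistry; sets out from 2 and 3, comes back at 8): the one-bond closure is given up for a [4+2] assembly of the ring. Wittig methylenation of 3 (Ph3P=CH2, THF) gives (E)-1-(3,4-dimethoxyphenyl)buta-1,3-diene F1. Knoevenagel condensation of 2 with paraformaldehyde (cat. piperidinium acetate, toluene, 60–80 °C) generates 4-methylene-bis-O-TBS-curcumin F2 in the presence of F1. F1 traps it in a normal-electron-demand Diels–Alder reaction with "ortho" orientation, giving the racemic cyclohexene F3. Preparative HPLC on a chiral stationary phase delivers the (R)-enantiomer, which is 8.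

**2. Step 4.**
- Risks:
  - Double alkylation of the diketone carbon.
  - Attack at an internal carbon of the pentadienyl complex.
  - Premature, non-selective cyclisation under the achiral catalyst.
- Fallback (sets out from 6, comes back at 7): the allylic alkylation is moved to a cheap nucleophile and the enone arms are built afterwards. Tsuji–Trost reaction of 6 with a large excess of acetylacetone gives 3-[(2E,4E)-5-(3,4-dimethoxyphenyl)penta-2,4-dien-1-yl]pentane-2,4-dione F4. A boron-templated double aldol condensation under Pabon conditions (B2O3, B(OBu)3, cat. n-BuNH2, EtOAc, then mild aqueous acid) follows. It uses two equivalents of 4-(tert-butyldimethylsilyloxy)-3-methoxybenzaldehyde F5 (from vanillin, TBSCl, imidazole) and gives 7. Any phenol set free is re-silylated as in step 1.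

**3. Step 3.**
- Risks: ionisation, allylic transposition or elimination of the doubly allylic, electron-rich carbonate during its formation or isolation.
- Fallback (sets out from 3, comes back at 7): a robust primary, fully conjugated electrophile that gives the same pentadienyl–Pd complex is used.
  - Horner–Wadsworth–Emmons olefination of 3 (triethyl phosphonoacetate, NaH, THF) gives ethyl (2E,4E)-5-(3,4-dimethoxyphenyl)penta-2,4-dienoate F6.
  - DIBAL-H reduction gives (2E,4E)-5-(3,4-dimethoxyphenyl)penta-2,4-dien-1-ol F7.
  - ClCO2Me/pyridine gives (2E,4E)-5-(3,4-dimethoxyphenyl)penta-2,4-dien-1-yl methyl carbonate F8.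
  - F8 replaces 6 under the conditions of step 4 and gives 7.

## Further compounds

F1 | step 5 | (E)-1-(3,4-dimethoxyphenyl)buta-1,3-diene | COc1ccc(/C=C/C=C)cc1OC
F2 | step 5 | 4-methylene-bis-O-TBS-curcumin | COc1cc(/C=C/C(=O)C(=C)C(=O)/C=C/c2ccc(O[Si](C)(C)C(C)(C)C)c(OC)c2)ccc1O[Si](C)(C)C(C)(C)C
F3 | step 5 | racemic cyclohexene (racemate of 8) | COc1cc(/C=C/C(=O)C2(C(=O)/C=C/c3ccc(O[Si](C)(C)C(C)(C)C)c(OC)c3)CCC=CC2c2ccc(OC)c(OC)c2)ccc1O[Si](C)(C)C(C)(C)C
F4 | step 4 | 3-[(2E,4E)-5-(3,4-dimethoxyphenyl)penta-2,4-dien-1-yl]pentane-2,4-dione | COc1ccc(/C=C/C=C/CC(C(C)=O)C(C)=O)cc1OC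
F5 | step 4 | 4-(tert-butyldimethylsilyloxy)-3-methoxybenzaldehyde | COc1cc(C=O)ccc1O[Si](C)(C)C(C)(C)C
F6 | step 3 | ethyl (2E,4E)-5-(3,4-dimethoxyphenyl)penta-2,4-dienoate | CCOC(=O)/C=C/C=C/c1ccc(OC)c(OC)c1
F7 | step 3 | (2E,4E)-5-(3,4-dimethoxyphenyl)penta-2,4-dien-1-ol | OC/C=C/C=C/c1ccc(OC)c(OC)c1
F8 | step 3 | (2E,4E)-5-(3,4-dimethoxyphenyl)penta-2,4-dien-1-yl methyl carbonate | COC(=O)OC/C=C/C=C/c1ccc(OC)c(OC)c1
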